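**Plan**

1. Retrosynthesis (ring numbered as in the target: C1 = CH–OAc, C2 = alkene carbon carrying the side chain, C3 = =CH, C4 = CMe2, C5 = CHBr, C6 = CH2): the side chain is taken back to a chloroacetyl group joined at a C2 iodide; C5–Br and C1–O are taken back to a 2,5-dienone; the ring is then cut at C1–C2 and C4–C5 into 3-methylbutan-2-one (1; C2–C3–C4) and methyl acrylate (2; C1–C6–C5).
2. Enabling feature: C3 bears only hydrogen and sits between C2 and the quaternary C4. Drawn as a ketone carbonyl, it makes C2 and C4 the two α-carbons of one ketone, a 1,3-bis-nucleophile that matches the acrylate as 1,3-bis-electrophile (β-carbon C5, acyl carbon C1).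
3. Forward: the six-membered ring is closed first, in one Michael–Claisen operation. The helper oxygen on C3 is then erased (enol ether, hydride, acid), which leaves the C2=C3 alkene and the C1 carbonyl; C2 is iodinated and the C5=C6 alkene is introduced.
4. HBr is added to C5 and the C1 ketone is reduced; the side chain is then joined at C2 (Stille), chlorinated, reduced and brominated.
5. Stereochemistry: C5 arises racemic and relays to C1 (hydride anti to Br, cis). The (1R,5S) series is selected by lipase acetylation, which also installs the acetate. The side-chain center is set by a catalyst-controlled CBS reduction and inverted in the final Appel bromination.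

Key step: step 1

Remark: compounds 6, 10 and 11 are racemic; the SMILES of 11 shows the enantiomer that is carried on after step 7.

**Step 1**
Reactants: 1 3-methylbutan-2-one; 2 methyl acrylate
Product: 4 4,4-dimethylcyclohexane-1,3-dione, via Michael adduct 3 (not isolated)
Conditions: KOtBu (2 equiv), THF, 0 °C to rt; then aq. HCl
Reagents that add atoms: none
Why: tert-Butoxide equilibrates the ketone enolates, and the more substituted enolate at the isopropyl carbon adds 1,4 to the acrylate (Michael addition, C4–C5 bond) to give keto ester 3; proton transfer then gives the methyl-ketone enolate, whose carbon acylates the ester (Claisen condensation, C1–C2 bond) with loss of methoxide. The closest known reaction type is the base-mediated Michael–Claisen [3+3] annulation of ketones with acrylates to cyclohexane-1,3-diones. The ring closes in a 6-(enolendo)-exo-trig mode. No stereocenter is formed. The step needs Michael addition at the tertiary α-carbon and acylation at the methyl group; the reverse pairing would give a 2,2-dimethyl-1,3-dione that has no acidic hydrogen between its carbonyls and reverts by retro-Claisen cleavage, whereas 4 is drained from the equilibria as its stabilised enolate, which is why a second equivalent of base is used.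

**Step 2**
Reactants: 4 4,4-dimethylcyclohexane-1,3-dione
Product: 5 6,6-dimethyl-3-(2-methylpropoxy)cyclohex-2-en-1-one
Conditions: 2-methylpropan-1-ol, TsOH·H2O (cat.), toluene, reflux, azeotropic removal of water
Reagents that add atoms: 2-methylpropan-1-ol, CC(C)CO
Why: Acid-catalysed enol etherification (vinylogous ester formation) of the 1,3-dione should take place at the less hindered C1 oxygen, remote from the gem-dimethyl group, which leaves the ketone next to C4 free for deletion of the C3 oxygen in the next step.

**Step 3**
Reactants: 5 6,6-dimethyl-3-(2-methylpropoxy)cyclohex-2-en-1-one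
Product: 7 4,4-dimethylcyclohex-2-en-1-one, via allylic alcohol 6 (not isolated)
Conditions: LiAlH4, Et2O, 0 °C; then 2 M HCl, rt
Reagents that add atoms: water, O
Why: Stork–Danheiser transposition: hydride adds 1,2 to the ketone and acid hydrolysis of the enol ether with loss of water moves the carbonyl to C1 and leaves the C2=C3 alkene, the carbinol center of 6 being destroyed so that its configuration is irrelevant.

**Step 4**
Reactants: 7 4,4-dimethylcyclohex-2-en-1-one
Product: 8 2-iodo-4,4-dimethylcyclohex-2-en-1-one
Conditions: I2, pyridine, CH2Cl2, 0 °C to rt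
Reagents that add atoms: iodine, II
Why: α-Iodination of the enone by addition–elimination (pyridine adds to C3, the enolate is iodinated at C2, pyridine is expelled) places the cross-coupling handle on C2 only.

**Step 5**
Reactants: 8 2-iodo-4,4-dimethylcyclohex-2-en-1-one
Product: 9 2-iodo-4,4-dimethylcyclohexa-2,5-dien-1-one
Conditions: IBX (2-iodoxybenzoic acid), DMSO, 65 °C
Reagents that add atoms: none
Why: IBX dehydrogenation of the ketone through its enol introduces the C5=C6 double bond, and since only C6 carries enolisable hydrogens the regiochemistry is unambiguous.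

**Step 6**
Reactants: 9 2-iodo-4,4-dimethylcyclohexa-2,5-dien-1-one
Product: 11 rac-(1R,5S)-5-bromo-2-iodo-4,4-dimethylcyclohex-2-en-1-ol, via β-bromo ketone 10 (not isolated)
Conditions: HBr (1.1 equiv, anhydrous solution in CH2Cl2), −40 °C; solvent removed cold; then NaBH4, CeCl3·7H2O, MeOH, −78 °C
Reagents that add atoms: hydrogen bromide, Br
Why: Conjugate hydrobromination followed by Luche reduction: bromide adds reversibly to C5 of the unsubstituted enone (the iodine-bearing, more substituted enone is kept under thermodynamic control), and the carbonyl is then reduced 1,2 with hydride delivered anti to the C5 bromine, so that OH and Br should end up cis.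

**Step 7**
Reactants: 11 rac-(1R,5S)-5-bromo-2-iodo-4,4-dimethylcyclohex-2-en-1-ol
Product: 12 (1R,5S)-5-bromo-2-iodo-4,4-dimethylcyclohex-2-en-1-yl acetate
Conditions: Candida antarctica lipase B (immobilised), vinyl acetate, tert-butyl methyl ether, 30 °C, stopped short of half conversion
Reagents that add atoms: vinyl acetate, CC(=O)OC=C
Why: Lipase-catalysed kinetic resolution by irreversible transesterification: by the empirical size rule for secondary alcohols (iodoalkene side large, CH2 side medium) the (1R)-alcohol should be acetylated, which selects the (1R,5S) enantiomer and installs the acetate of the target, while the (1S,5R)-alcohol is left behind.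

**Step 8**
Reactants: 12 (1R,5S)-5-bromo-2-iodo-4,4-dimethylcyclohex-2-en-1-yl acetate; 13 tributyl(1-ethoxyethenyl)stannane
Product: 14 (1R,5S)-5-bromo-2-(1-ethoxyethenyl)-4,4-dimethylcyclohex-2-en-1-yl acetate
Conditions: Pd2(dba)3 (cat.), AsPh3, CuI, NMP, rt
Reagents that add atoms: none
Why: Stille coupling of the vinyl iodide with the α-alkoxyvinylstannane at room temperature, where oxidative addition into the carbon–iodine bond is much faster than ionisation of the hindered allylic acetate or reaction at the secondary alkyl bromide, and no stereocenter is touched.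

**Step 9**
Reactants: 14 (1R,5S)-5-bromo-2-(1-ethoxyethenyl)-4,4-dimethylcyclohex-2-en-1-yl acetate
Product: 15 (1R,5S)-5-bromo-2-(2-chloroacetyl)-4,4-dimethylcyclohex-2-en-1-yl acetate
Conditions: N-chlorosuccinimide, THF/H2O (4:1), 0 °C
Reagents that add atoms: N-chlorosuccinimide, O=C1CCC(=O)N1Cl; water, O
Why: Electrophilic chlorination of the enol ether at its terminal CH2 and hydrolysis of the resulting oxocarbenium ion (halogenation of an enol ether to an α-halo ketone) should give the chloromethyl ketone regiospecifically.

**Step 10**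
Reactants: 15 (1R,5S)-5-bromo-2-(2-chloroacetyl)-4,4-dimethylcyclohex-2-en-1-yl acetate
Product: 16 (1R,5S)-5-bromo-2-[(1S)-2-chloro-1-hydroxyethyl]-4,4-dimethylcyclohex-2-en-1-yl acetate
Conditions: (S)-CBS catalyst [(3aS)-1-methyl-3,3-diphenyltetrahydro-1H,3H-pyrrolo[1,2-c][1,3,2]oxazaborole, 20 mol %], BH3·SMe2, THF, −30 °C; MeOH quench
Reagents that add atoms: none
Why: Corey–Bakshi–Shibata reduction, in which the catalyst binds the ketone with the fully substituted alkenyl group as the large and CH2Cl as the small substituent and delivers hydride to give the (S)-carbinol under catalyst control, with 1,2-reduction only.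

**Step 11**
Reactants: 16 (1R,5S)-5-bromo-2-[(1S)-2-chloro-1-hydroxyethyl]-4,4-dimethylcyclohex-2-en-1-yl acetate
Product: 17 (1R,5S)-5-bromo-2-[(1R)-1-bromo-2-chloroethyl]-4,4-dimethylcyclohex-2-en-1-yl acetate
Conditions: CBr4, PPh3, CH2Cl2, −20 to 0 °C
Reagents that add atoms: carbon tetrabromide, BrC(Br)(Br)Br
Why: Appel reaction, in which the oxyphosphonium of the secondary alcohol is displaced by bromide in an SN2 step with inversion ((S)-alcohol to (R)-bromide), SN2′ attack at C3 being blocked by the neighbouring quaternary C4 and ionisation being disfavoured by the β-chlorine.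

**Compound list**

1 | 3-methylbutan-2-one | CC(=O)C(C)C | starting material
2 | methyl acrylate | C=CC(=O)OC | starting material
3 | methyl 4,4-dimethyl-5-oxohexanoate | COC(=O)CCC(C)(C)C(C)=O | intermediate (not isolated)
4 | 4,4-dimethylcyclohexane-1,3-dione | O=C1CC(=O)C(C)(C)CC1 | intermediate
5 | 6,6-dimethyl-3-(2-methylpropoxy)cyclohex-2-en-1-one | CC(C)COC1=CC(=O)C(C)(C)CC1 | intermediate
6 | 6,6-dimethyl-3-(2-methylpropoxy)cyclohex-2-en-1-ol (racemic) | CC(C)COC1=CC(O)C(C)(C)CC1 | intermediate (not isolated)
7 | 4,4-dimethylcyclohex-2-en-1-one | CC1(C)C=CC(=O)CC1 | intermediate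
8 | 2-iodo-4,4-dimethylcyclohex-2-en-1-one | CC1(C)C=C(I)C(=O)CC1 | intermediate
9 | 2-iodo-4,4-dimethylcyclohexa-2,5-dien-1-one | CC1(C)C=CC(=O)C(I)=C1 | intermediate
10 | 5-bromo-2-iodo-4,4-dimethylcyclohex-2-en-1-one (racemic) | CC1(C)C=C(I)C(=O)CC1Br | intermediate (not isolated)
11 | rac-(1R,5S)-5-bromo-2-iodo-4,4-dimethylcyclohex-2-en-1-ol (cis, racemate) | O[C@@H]1C[C@H](Br)C(C)(C)C=C1I | intermediate
12 | (1R,5S)-5-bromo-2-iodo-4,4-dimethylcyclohex-2-en-1-yl acetate | CC(=O)O[C@@H]1C[C@H](Br)C(C)(C)C=C1I | intermediate
13 | tributyl(1-ethoxyethenyl)stannane | CCOC(=C)[Sn](CCCC)(CCCC)CCCC | starting material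
14 | (1R,5S)-5-bromo-2-(1-ethoxyethenyl)-4,4-dimethylcyclohex-2-en-1-yl acetate | CC(=O)O[C@@H]1C[C@H](Br)C(C)(C)C=C1C(=C)OCC | intermediate
15 | (1R,5S)-5-bromo-2-(2-chloroacetyl)-4,4-dimethylcyclohex-2-en-1-yl acetate | CC(=O)O[C@@H]1C[C@H](Br)C(C)(C)C=C1C(=O)CCl | intermediate
16 | (1R,5S)-5-bromo-2-[(1S)-2-chloro-1-hydroxyethyl]-4,4-dimethylcyclohex-2-en-1-yl acetate | CC(=O)O[C@@H]1C[C@H](Br)C(C)(C)C=C1[C@H](O)CCl | intermediate
17 | (1R,5S)-5-bromo-2-[(1R)-1-bromo-2-chloroethyl]-4,4-dimethylcyclohex-2-en-1-yl acetate | CC(=O)O[C@@H]1C[C@H](Br)C(C)(C)C=C1[C@@H](Br)CCl | target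

**Totals**

Total step count: 11. Longest linear sequence: 11 steps (from 1 or 2 to 17).

**Steps most likely to fail**

Step 6. The protonated dienone may undergo the 1,2-methyl shift of a dienone–phenol rearrangement, or 10 may lose HBr again before or during the reduction. Fallback: starting from 9, bromotrimethylsilane (CH2Cl2, −78 °C) adds 1,4 to the unsubstituted enone without protic acid and traps the adduct as [(3-bromo-6-iodo-4,4-dimethylcyclohexa-1,5-dien-1-yl)oxy]trimethylsilane F1. F1 is added to NaBH4/CeCl3·7H2O in MeOH at −78 °C, where methanolysis releases 10 and hydride reduces it at once; the route is rejoined at 11.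

Step 7. Acyl transfer to the carbinol flanked by the iodoalkene may be slow or poorly enantioselective. Fallback: starting from 11, esterification with (2S)-2-methoxy-2-phenylacetic acid (DCC, DMAP, CH2Cl2) gives the diastereomeric esters (1R,5S)-5-bromo-2-iodo-4,4-dimethylcyclohex-2-en-1-yl (2S)-2-methoxy-2-phenylacetate F2 and its (1S,5R) ring diastereomer F3, which are separated by chromatography or crystallisation. Methanolysis of F2 (K2CO3, MeOH, 0 °C) gives the enantiopure (1R,5S)-5-bromo-2-iodo-4,4-dimethylcyclohex-2-en-1-ol F4, and Ac2O/pyridine/DMAP converts it into 12, where the route is rejoined.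

Step 5. Overoxidation or loss of iodine may occur at the temperature the IBX dehydrogenation needs. Fallback: starting from 8, lithium diisopropylamide (THF, −78 °C) and PhSeCl give 2-iodo-4,4-dimethyl-6-(phenylselanyl)cyclohex-2-en-1-one F5. H2O2/pyridine (CH2Cl2, 0 °C) oxidises it to the selenoxide 2-iodo-4,4-dimethyl-6-(phenylseleninyl)cyclohex-2-en-1-one F6, which undergoes syn-elimination to 9, where the route is rejoined.

**Further compounds**

F1 | step 6 | [(3-bromo-6-iodo-4,4-dimethylcyclohexa-1,5-dien-1-yl)oxy]trimethylsilane (racemic) | C[Si](C)(C)OC1=CC(Br)C(C)(C)C=C1I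
F2 | step 7 | (1R,5S)-5-bromo-2-iodo-4,4-dimethylcyclohex-2-en-1-yl (2S)-2-methoxy-2-phenylacetate | CO[C@H](C(=O)O[C@@H]1C[C@H](Br)C(C)(C)C=C1I)c1ccccc1
F3 | step 7 | (1S,5R)-5-bromo-2-iodo-4,4-dimethylcyclohex-2-en-1-yl (2S)-2-methoxy-2-phenylacetate | CO[C@H](C(=O)O[C@H]1C[C@@H](Br)C(C)(C)C=C1I)c1ccccc1
F4 | step 7 | (1R,5S)-5-bromo-2-iodo-4,4-dimethylcyclohex-2-en-1-ol (single enantiomer) | O[C@@H]1C[C@H](Br)C(C)(C)C=C1I
F5 | step 5 | 2-iodo-4,4-dimethyl-6-(phenylselanyl)cyclohex-2-en-1-one (racemic) | O=C1C(I)=CC(C)(C)CC1[Se]c1ccccc1
F6 | step 5 | 2-iodo-4,4-dimethyl-6-(phenylseleninyl)cyclohex-2-en-1-one | O=C1C(I)=CC(C)(C)CC1[Se](=O)c1ccccc1
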